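(The earlier runs and the new flask were generated by integration from invented constants.)

Substrate that was charged and can no longer be seen must stand somewhere, so you can split its loss into branches and give each branch a share.

in all of them: substrate 12 mM
- larch: partner 3 equiv; second reagent 1.4 equiv; third reagent 1.1 equiv; run made earlier
- alder: partner 3 equiv; second reagent 12 equiv; third reagent 1.1 equiv; run made earlier
- north-east: partner 3.00 equiv; second reagent 1.00 equiv; third reagent 1.10 equiv; time 10 h
- south-west: partner 3.00 equiv; second reagent 2.00 equiv; third reagent 1.10 equiv; time 10 h
- east: partner 3.00 equiv; second reagent 4.00 equiv; third reagent 1.10 equiv; time 10 h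
- south-east: partner 3.00 equiv; second reagent 8.00 equiv; third reagent 1.10 equiv; time 10 h

| run | time / h | target / % | substrate / % |
|---|---|---|---|
| larch | 0.417 | 0.8 | 72.6 |
| larch | 0.833 | 0 | 52.9 |
| larch | 1.33 | 0 | 38.2 |
| larch | 2.50 | 1.4 | 16.4 |
| larch | 5.00 | 5.9 | 3.8 |
| alder | 0.417 | 0 | 31.4 |
| alder | 1.33 | 0.4 | 2.7 |
| alder | 2.50 | 2.5 | 0.7 |
| alder | 4.00 | 3.6 | 0.8 |
| alder | 5.00 | 3.5 | 0.2 |

(standard deviation of a reading: 0.5 percentage points)

- what was read earlier has a scatter of 0.5 percentage points, one standard deviation
- "hardly changes" means that all values lie within two and a half points (for a concentration: within two and a half percent of the largest)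

- amount of target at the end, in percent of the substrate charged for north-east, south-west, east, south-east, in this order
- the shape of the row from first to last (rises all the way / falls all the way / hardly changes / rises, then falls / falls, then rises)

In the larch run at 5.00 h you read 3.8% substrate and 5.9% target, so 90.3% of the charge stands in something unread.

Compare rates at one moment, the start. If you treat the substrate's loss as pseudo-first-order, one reading per run gives a rate constant: 0.724 h⁻¹ for larch and 2.78 h⁻¹ for alder. I draw a straight line through these two points, which nothing yet tests. Carried back to no second reagent, it leaves a base constant of 0.452 h⁻¹, and the alder run has 2.33 h⁻¹ on top of that, a part which on this line grows in step with the equivalents of second reagent. The base constant over the whole constant gives 70.0% for north-east. I call this the kept share: the part of the substrate's early loss that does not depend on second reagent.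

Set the two runs side by side, at 5.00 h:

- larch: kept share 62.5%, target 5.9%, target per kept share 9.44%
- alder: kept share 16.3%, target 3.5%, target per kept share 21.5%

Read the first column: from larch to alder the kept share falls by a factor of 3.83. Read the second: target falls by a factor of just 1.69. The third column therefore rises by a factor of 2.28: on these readings, the alder run keeps a smaller share of its substrate, yet shows more target per kept share at that time.

Now apply the kept share to the asked flasks: 70.0%, 53.8%, 36.8% and 22.6%. The first doubling loses about a quarter of the share, and the last loses 38.6%. The last doubling thus loses more of the share than the first, so I expect the gain in target per kept share to outweigh the loss at first and not later. I commit to the shape, not to numbers: the row rises, then falls.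

The forecast gives 12.5%, 11.5%, 8.5% and 5.5%, with the shape falls all the way; in its words, “The first two are close, so the early trend is uncertain.”

The flask gives 9.49%, 12.0%, 10.3% and 6.44%, so the shape is rises, then falls, and the row turns at 2.2 equiv.

    substrate + partner → intermediate A (k = 0.00420 L mol⁻¹ s⁻¹)
    substrate + second reagent → side product (k = 0.00440 L mol⁻¹ s⁻¹)
    partner + target → over-reaction product (k = 0.00180 L mol⁻¹ s⁻¹)
    second reagent + intermediate A → intermediate B (k = 0.00380 L mol⁻¹ s⁻¹)
    third reagent + intermediate B → target (k = 0.00260 L mol⁻¹ s⁻¹)

In north-east at the start, substrate goes to intermediate A 2.9 times as fast as to side product, a share of 74.4% beside the kept share of 70.0%, and by 10.0 h that ratio has drifted up to 5.6, while side product stands at 24.2%, less than the 30.0% that the kept share of the start leaves for it. In the second flask, south-east, the kept share of the start leaves 77.4% for side product, and at 10.0 h side product stands lower, at 73.5%.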